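**Plan**
1. Common core: a trans-(7S,8S)-1,4-benzodioxane. C7 carries the syringyl ring and O–C3'. C8 carries C9H2OH and O–C4', which is para to the C1' side chain.
2. Differences: C5' (H or OMe) and the end of the C1' chain (enal or allylic alcohol).
3. Shared intermediate 11: the closed, fully masked core with Br at C5' and a dioxolane-masked CHO at C1' (phenol as MOM ether, C9–OH as TBS ether).
4. Enabling feature 1: C8 lies between C7 and C9. With C7 as ketone and C9 as ester its C–H is labile, so ATH-DKR can funnel a racemate into the one syn C7/C8 pair that maps onto the trans ring.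
5. Enabling feature 2: C4'–O is flanked by C3' (ring oxygen) and C5' (variable site). A C2v 2,6-dibromophenol makes ring closure regiochemically degenerate and leaves the second Br as the handle.
6. Retrosynthetic cuts, in order: C3'–O7 (Pd aryl etherification), C7–H (ATH-DKR), C8–O4' (SN2 on an α-bromo-β-keto ester), C8–C9 (Claisen carbomethoxylation).
7. Rings: both arenes are bought. The dioxane ring is the only ring made (step 9).
8. Branches: C–Br goes to C–H or C–OMe first, because RLi and Pd/alkoxide would not spare an enal or a free phenol. One acid step then unmasks everything, a Wittig reaction gives the enals, and target 18 is reduced to the alcohol.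

Key step: step 6
Shared intermediate: compound 11

Locants: C7 = ArCH–O, C8 = CH(CH2OH)–O, C9 = CH2OH. Primed locants refer to the benzodioxane arene (C1' chain carbon, C3'–O–C7, C4'–O–C8, C5' variable site).
Assumption: the (R,R)-Ru complex is assigned from the usual aryl-ketone model of Ru–TsDPEN reductions, with the aryl group beside the η6-arene.

**Trunk**

Step 1
Reactants: 1 acetosyringone
Product: 2 1-[3,5-dimethoxy-4-(methoxymethoxy)phenyl]ethanone
Conditions: MOMCl, iPr2NEt, CH2Cl2, 0 °C to rt
Reagents that add atoms: chloromethyl methyl ether, COCCl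
Why: Williamson-type O-alkylation of the only OH; the MOM ether should withstand base, hydride, RLi and Pd and falls in the final acid step.

Step 2
Reactants: 2 MOM-protected acetosyringone
Product: 3 methyl 3-[3,5-dimethoxy-4-(methoxymethoxy)phenyl]-3-oxopropanoate
Conditions: NaH (2.5 equiv), (MeO)2CO, THF, reflux; AcOH quench
Reagents that add atoms: dimethyl carbonate, COC(=O)OC
Why: Crossed Claisen carbomethoxylation of the methyl ketone enolate, driven by deprotonation of the β-keto ester formed; it installs C9.

Step 3
Reactants: 3 β-keto ester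
Product: 4 methyl 2-bromo-3-[3,5-dimethoxy-4-(methoxymethoxy)phenyl]-3-oxopropanoate (racemic)
Conditions: NBS (1.0 equiv), Mg(ClO4)2 (cat.), EtOAc, 0 °C to rt
Reagents that add atoms: N-bromosuccinimide, O=C1CCC(=O)N1Br
Why: Electrophilic α-bromination through the Mg-chelated enol, which is far more nucleophilic than the acyl-deactivated arene, so the ring should stay unbrominated.

Step 4
Reactants: 5 3,5-dibromo-4-hydroxybenzaldehyde
Product: 6 2,6-dibromo-4-(1,3-dioxolan-2-yl)phenol
Conditions: HOCH2CH2OH, p-TsOH (cat.), toluene, Dean–Stark reflux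
Reagents that add atoms: ethylene glycol, OCCO
Why: Acid-catalysed acetalisation with azeotropic removal of water; the mask keeps the aldehyde out of steps 6 and 7 and removes the para acceptor that could allow a Smiles-type O-to-O aryl shift of the C7 alkoxide in step 9.

Step 5
Reactants: 4 α-bromo-β-keto ester; 6 dibromophenol acetal
Product: 7 methyl 2-[2,6-dibromo-4-(1,3-dioxolan-2-yl)phenoxy]-3-[3,5-dimethoxy-4-(methoxymethoxy)phenyl]-3-oxopropanoate (racemic, C8 labile)
Conditions: K2CO3, acetone, rt to 40 °C
Reagents that add atoms: none
Why: SN2 (Williamson) displacement at a carbon activated by two carbonyl groups; the weakly basic phenoxide of 6 should not tie up 4 as its enolate, the single OH of 6 fixes the O4'–C8 connectivity, and the racemic C8 is of no consequence because it is labile.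

Step 6
Reactants: 7 racemic α-aryloxy-β-keto ester
Product: 8 methyl (2R,3S)-2-[2,6-dibromo-4-(1,3-dioxolan-2-yl)phenoxy]-3-hydroxy-3-[3,5-dimethoxy-4-(methoxymethoxy)phenyl]propanoate (syn)
Conditions: RuCl[(R,R)-Teth-TsDPEN] (1 mol %), HCO2H/Et3N 5:2, CH2Cl2, 30 °C
Reagents that add atoms: none
Why: Noyori–Ikariya asymmetric transfer hydrogenation run as a dynamic kinetic resolution, the closest known case being the syn-selective ATH-DKR of α-alkoxy-β-keto esters: formate converts the 16-electron Ru amide into the Ru–H/N–H species, which hands hydride to C7 and a proton to O7 through the six-membered outer-sphere transition state. The C8–H of 7 is flanked by the C7 ketone, the C9 ester and an electron-poor aryloxy oxygen, so Et3N should interconvert the two enantiomers of 7 through the achiral enol much faster than either is reduced, and the whole racemate drains through the faster-reacting one. C7 is controlled by the catalyst: the CH/π contact between the η6-arene of the (R,R)-complex and the syringyl ring presents the Re face of the ketone to Ru–H and gives 7S. C8 is controlled by matching of substrate and catalyst: only the (8R)-ketone can adopt the Felkin-type, dipole-minimised conformation (C8–OAr anti to the incoming hydride, ester turned away from the sulfonamide) on that face, which gives the syn pair, the open-chain equivalent of the trans ring. No ring is closed here. The step needs chemoselectivity for the one ketone, secured by the aldehyde mask of step 4 and by the inertness of ester, acetals and C–Br bonds to Ru–H at 30 °C, and it needs racemisation to outrun reduction, secured by an electron-rich, slowly reduced syringyl ketone next to an unusually acidic C8–H.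

Step 7
Reactants: 8 syn hydroxy ester
Product: 9 (1S,2S)-2-[2,6-dibromo-4-(1,3-dioxolan-2-yl)phenoxy]-1-[3,5-dimethoxy-4-(methoxymethoxy)phenyl]propane-1,3-diol
Conditions: LiBH4, THF, 0 °C to rt
Reagents that add atoms: none
Why: Ester reduction with LiBH4, assisted by the neighbouring alkoxide and fast enough at low temperature to forestall retro-aldol or C8 epimerisation; no bond to C7 or C8 is broken, and the C8 descriptor changes from R to S only through CIP priorities.

Step 8
Reactants: 9 1,3-diol
Product: 10 (1S,2S)-3-(tert-butyldimethylsilyloxy)-2-[2,6-dibromo-4-(1,3-dioxolan-2-yl)phenoxy]-1-[3,5-dimethoxy-4-(methoxymethoxy)phenyl]propan-1-ol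
Conditions: TBSCl (1.05 equiv), imidazole, CH2Cl2, 0 °C
Reagents that add atoms: tert-butyldimethylsilyl chloride, CC(C)(C)[Si](C)(C)Cl
Why: Selective silylation of the unhindered primary C9–OH over the secondary benzylic C7–OH; it is needed because C9–OH would otherwise close an isomeric six-membered ring in step 9.

Step 9
Reactants: 10 mono-TBS alcohol
Product: 11 (7S,8S)-trans core: (2S,3S)-5-bromo-3-(tert-butyldimethylsilyloxymethyl)-2-[3,5-dimethoxy-4-(methoxymethoxy)phenyl]-7-(1,3-dioxolan-2-yl)-2,3-dihydro-1,4-benzodioxine
Conditions: Pd(OAc)2 (3 mol %), 2-(di-tert-butylphosphino)-1,1'-binaphthyl (4 mol %), Cs2CO3, toluene, 70 °C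
Reagents that add atoms: none
Why: Pd-catalysed intramolecular aryl etherification (Buchwald–Hartwig C–O coupling) closes the dioxane ring at C3'–O7; the two C–Br bonds are interchanged by rotation about C4'–O, so either gives the same product, no bond at C7 or C8 is broken, so syn becomes trans with retention, and the bulky ligand favours reductive elimination over β-hydride elimination.

**Branches**

Branch to CNP0211211.1 (compound 15)

Step 10
Reactants: 11 shared bromide
Product: 13 debrominated core (11 with H at C5'), via C5'-aryllithium 12 (not isolated)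
Conditions: n-BuLi (1.1 equiv), THF, −78 °C; then H2O
Reagents that add atoms: none
Why: Bromine–lithium exchange followed by protonation; the single C–Br bond exchanges at −78 °C much faster than n-BuLi can deprotonate next to OMOM, at C7–H or at the acetal C–H, and every other group is an ether or acetal.

Step 11
Reactants: 13 debrominated core
Product: 14 (7S,8S)-hydroxy aldehyde: trans-3-(4-hydroxy-3,5-dimethoxyphenyl)-2-(hydroxymethyl)-2,3-dihydro-1,4-benzodioxine-6-carbaldehyde
Conditions: 2 M aq HCl/THF 1:2, 45 °C
Reagents that add atoms: water, O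
Why: Acid hydrolysis removes dioxolane, MOM and primary TBS in one operation; any reversible ionisation of the C7–O3' bond once the phenol is free leaves C8 untouched, and re-closure favours the diequatorial trans ring.

Step 12
Reactants: 14 hydroxy aldehyde
Product: 15 CNP0211211.1
Conditions: Ph3P=CHCHO (1.2 equiv), THF/toluene, 80 °C
Reagents that add atoms: (triphenylphosphoranylidene)acetaldehyde, O=CC=P(c1ccccc1)(c1ccccc1)c1ccccc1
Why: Wittig olefination with a stabilised ylide, which should give the E-enal; the aryl aldehyde is the only electrophile, and the ylide is too weak a base to deprotonate the phenol or the alcohol.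

Branch to the target (compound 18)

Step 13
Reactants: 11 shared bromide
Product: 16 C5'-methoxy core (11 with OMe in place of Br)
Conditions: tBuBrettPhos Pd G3 (2 mol %), NaOtBu (1.4 equiv), MeOH (5 equiv), 1,4-dioxane, 50 °C
Reagents that add atoms: methanol, CO
Why: Pd-catalysed C–O coupling of an aryl bromide with methanol at the single C–Br bond; the bulky biaryl phosphine speeds reductive elimination over β-hydride loss from Pd–OMe, and acetal, MOM and TBS groups tolerate alkoxide.

Step 14
Reactants: 16 C5'-methoxy core
Product: 17 (7S,8S)-hydroxy aldehyde of the methoxy series: trans-3-(4-hydroxy-3,5-dimethoxyphenyl)-2-(hydroxymethyl)-8-methoxy-2,3-dihydro-1,4-benzodioxine-6-carbaldehyde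
Conditions: 2 M aq HCl/THF 1:2, 45 °C
Reagents that add atoms: water, O
Why: The same one-pot acid hydrolysis of dioxolane, MOM and TBS as in step 11, with the same safeguard for C7 through the untouched C8.

Step 15
Reactants: 17 hydroxy aldehyde
Product: 18 target
Conditions: Ph3P=CHCHO (1.2 equiv), THF/toluene, 80 °C
Reagents that add atoms: (triphenylphosphoranylidene)acetaldehyde, O=CC=P(c1ccccc1)(c1ccccc1)c1ccccc1
Why: Wittig olefination with the stabilised formyl ylide at the only aldehyde should give the E-enal; free OH groups are tolerated.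

Branch to CID11188887 (compound 19)

Step 16
Reactants: 18 target
Product: 19 CID11188887
Conditions: NaBH4, CeCl3·7H2O, MeOH/THF, −20 to 0 °C
Reagents that add atoms: none
Why: Luche 1,2-reduction of the only carbonyl group; the hard Ce-modified borohydride attacks C=O rather than the conjugated C=C, and the near-neutral medium keeps the phenol protonated, so the C7–O3' bond is not put at risk.

**Compound list**
1 | acetosyringone | CC(=O)c1cc(OC)c(O)c(OC)c1 | starting material
2 | 1-[3,5-dimethoxy-4-(methoxymethoxy)phenyl]ethanone | CC(=O)c1cc(OC)c(OCOC)c(OC)c1 | intermediate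
3 | methyl 3-[3,5-dimethoxy-4-(methoxymethoxy)phenyl]-3-oxopropanoate | COC(=O)CC(=O)c1cc(OC)c(OCOC)c(OC)c1 | intermediate
4 | methyl 2-bromo-3-aryl-3-oxopropanoate (racemic) | COC(=O)C(Br)C(=O)c1cc(OC)c(OCOC)c(OC)c1 | intermediate
5 | 3,5-dibromo-4-hydroxybenzaldehyde | O=Cc1cc(Br)c(O)c(Br)c1 | starting material
6 | 2,6-dibromo-4-(1,3-dioxolan-2-yl)phenol | Oc1c(Br)cc(cc1Br)C1OCCO1 | intermediate
7 | racemic α-aryloxy-β-keto ester | COC(=O)C(Oc1c(Br)cc(cc1Br)C1OCCO1)C(=O)c1cc(OC)c(OCOC)c(OC)c1 | intermediate
8 | (2R,3S)-syn hydroxy ester | COCOc1c(OC)cc(cc1OC)[C@H](O)[C@@H](Oc1c(Br)cc(cc1Br)C1OCCO1)C(=O)OC | intermediate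
9 | (1S,2S)-1,3-diol | COCOc1c(OC)cc(cc1OC)[C@H](O)[C@@H](Oc1c(Br)cc(cc1Br)C1OCCO1)CO | intermediate
10 | (1S,2S)-C9-TBS ether, free C7–OH | COCOc1c(OC)cc(cc1OC)[C@H](O)[C@@H](Oc1c(Br)cc(cc1Br)C1OCCO1)CO[Si](C)(C)C(C)(C)C | intermediate
11 | shared C5'-bromo trans core | COc1cc([C@@H]2Oc3cc(C4OCCO4)cc(Br)c3O[C@H]2CO[Si](C)(C)C(C)(C)C)cc(OC)c1OCOC | intermediate
12 | C5'-aryllithium (not isolated) | COc1cc([C@@H]2Oc3cc(C4OCCO4)cc([Li])c3O[C@H]2CO[Si](C)(C)C(C)(C)C)cc(OC)c1OCOC | intermediate
13 | debrominated protected core | COc1cc([C@@H]2Oc3cc(C4OCCO4)ccc3O[C@H]2CO[Si](C)(C)C(C)(C)C)cc(OC)c1OCOC | intermediate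
14 | hydroxy aldehyde, H series | COc1cc([C@@H]2Oc3cc(C=O)ccc3O[C@H]2CO)cc(OC)c1O | intermediate
15 | CNP0211211.1 | COc1cc([C@@H]2Oc3cc(/C=C/C=O)ccc3O[C@H]2CO)cc(OC)c1O | target
16 | C5'-methoxy protected core | COc1cc([C@@H]2Oc3cc(C4OCCO4)cc(OC)c3O[C@H]2CO[Si](C)(C)C(C)(C)C)cc(OC)c1OCOC | intermediate
17 | hydroxy aldehyde, OMe series | COc1cc([C@@H]2Oc3cc(C=O)cc(OC)c3O[C@H]2CO)cc(OC)c1O | intermediate
18 | target | COc1cc([C@@H]2Oc3cc(/C=C/C=O)cc(OC)c3O[C@H]2CO)cc(OC)c1O | target
19 | CID11188887 | COc1cc([C@@H]2Oc3cc(/C=C/CO)cc(OC)c3O[C@H]2CO)cc(OC)c1O | target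

Totals for CNP0211211.1 (compound 15): total step count 12, longest linear sequence 11
Totals for the target (compound 18): total step count 12, longest linear sequence 11
Totals for CID11188887 (compound 19): total step count 13, longest linear sequence 12

**Steps most likely to fail**

Step 6. The hindered 2,6-dibromoaryloxy group may blur the matched/mismatched discrimination, or reduction may outpace racemisation. Either would erode diastereo- and enantioselectivity.

The fallback replaces the reduction by an auxiliary-controlled C7–C8 bond formation. It sets out from 6 and comes back at 9.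
- Syringaldehyde is protected (MOMCl, iPr2NEt) to 3,5-dimethoxy-4-(methoxymethoxy)benzaldehyde F1.
- Phenol 6 is alkylated with commercial (R)-4-benzyl-3-(chloroacetyl)oxazolidin-2-one (K2CO3, NaI, acetone) to the aryloxyacetyl imide F2.
- Bu2BOTf/Et3N (CH2Cl2, −78 to 0 °C) and F1 should give the Evans syn aldol adduct F3 through the Z-boron enolate and a Zimmerman–Traxler chair.
- LiBH4 (THF/MeOH, 0 °C) removes the auxiliary reductively and delivers diol 9.

Step 9. β-Hydride elimination from the secondary Pd alkoxide, with ketone formation and hydrodebromination, may compete with a slow reductive elimination next to the bulky ether.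

The fallback reverses the polarity of C3' and closes the ring oxidatively. It sets out from 10 and comes back at 11.
- n-BuLi (2.1 equiv, THF, −78 °C) should convert 10 into the lithium alkoxide/C3'-aryllithium F4. The two bromines are equivalent, and a second exchange on the dianion is disfavoured.
- B(OMe)3 followed by aq NH4Cl gives the C3'-boronic acid F5.
- Cu(OAc)2, DMAP, 4 Å sieves, O2, CH2Cl2, rt (Chan–Lam oxidative C–O coupling) joins O7 to C3' with retention at C7 and gives 11. A β-hydride pathway is not expected with Cu.

Step 15 (the same reaction type as step 12). Olefination of the electron-rich aldehyde may be sluggish, and the more electrophilic enal formed may be homologated a second time.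

The fallback makes the C7'=C8' bond by metathesis. It sets out from 17 and comes back at 18.
- Ph3P=CH2 (excess, from Ph3PCH3Br/KOtBu, THF, 0 °C to rt) converts 17 into the C1'-styrene F6.
- Cross metathesis with crotonaldehyde (excess, Hoveyda–Grubbs II, CH2Cl2, 40 °C) should give the E-enal 18. The enal formed is a poor metathesis partner and cannot grow further.

**Further compounds**
F1 | step 6 | 3,5-dimethoxy-4-(methoxymethoxy)benzaldehyde | COCOc1c(OC)cc(C=O)cc1OC
F2 | step 6 | (R)-4-benzyl-3-{2-[2,6-dibromo-4-(1,3-dioxolan-2-yl)phenoxy]acetyl}oxazolidin-2-one | O=C(COc1c(Br)cc(cc1Br)C1OCCO1)N1[C@H](Cc2ccccc2)COC1=O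
F3 | step 6 | Evans syn aldol adduct (2R,3S in the acyl chain) | COCOc1c(OC)cc(cc1OC)[C@H](O)[C@@H](Oc1c(Br)cc(cc1Br)C1OCCO1)C(=O)N1[C@H](Cc2ccccc2)COC1=O
F4 | step 9 | lithium alkoxide/C3'-aryllithium of 10 | COCOc1c(OC)cc(cc1OC)[C@H](O[Li])[C@@H](Oc1c([Li])cc(cc1Br)C1OCCO1)CO[Si](C)(C)C(C)(C)C
F5 | step 9 | C3'-boronic acid | COCOc1c(OC)cc(cc1OC)[C@H](O)[C@@H](Oc1c(cc(cc1Br)C1OCCO1)B(O)O)CO[Si](C)(C)C(C)(C)C
F6 | step 15 | C1'-styrene of the methoxy series | COc1cc([C@@H]2Oc3cc(C=C)cc(OC)c3O[C@H]2CO)cc(OC)c1O
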